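**Plan**

- Retrosynthesis: the acetates and both aldehydes go back to the alcohol level. C6–OH/C5–H is removed as a syn hydroboration of C5=C6 and C9–OH as an enolate hydroxylation, leaving a ring B 5,7-diene 11,12-diester. Ring B is then cut at C6–C7 and C9–C10.
- Enabling feature: in ring B the C7=C8 alkene lies between oxygenated C6 (next to the C5 methine) and the fully substituted C9/C10 pair. One formal dehydration across C5–C6 makes ring B a cyclohexa-1,3-diene (C5=C6–C7=C8) whose sp3 atoms C9 and C10 are the termini of the hexatriene C10=C5–C6=C7–C8=C9. The C10=C5 end of that triene is the ring A alkene of a β-cyclocitral-type aldehyde; the rest is a butenedioate unit carrying C11 and C12.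
- Forward order: ring A is bought (enone 1) and converted to aldehyde 7. Phosphonate 10 supplies C7–C9, C11 and C12. One pot joins them at C6=C7 and closes ring B at C9–C10. Then follow C9–OH, ester reduction, hydroboration, acetylation and oxidation.
- Stereochemistry: C1 from a CBS reduction; C10 from torquoselective ring closure anti to the C1 pivalate; C9, C5 and C6 from attack on the α-face, opposite the axial C10 methyl (enolate hydroxylation, syn hydroboration).

Key step: step 8

Remark: drimane numbering is used (ring A C1–C5/C10, ring B C5–C10, C11 on C9, C12 on C8, C15 on C10; β is the face of the C10 methyl); compounds 1, 2 and 8 are taken as commercial.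

**Route**

Step 1
Reactants: 1 2,6,6-trimethylcyclohex-2-en-1-one; 2 vinylmagnesium bromide
Product: 3 2,6,6-trimethyl-1-vinylcyclohex-2-en-1-ol (racemic)
Conditions: CeCl3, THF, −78 → 0 °C; aq. NH4Cl
Reagents that add atoms: none
Why: CeCl3-promoted 1,2-addition of the Grignard reagent to the hindered enone carbonyl should give the tertiary bis-allylic alcohol, whose stereocentre is erased in step 2.

Step 2
Reactants: 3 2,6,6-trimethyl-1-vinylcyclohex-2-en-1-ol
Product: 4 2,4,4-trimethyl-3-vinylcyclohex-2-en-1-one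
Conditions: pyridinium chlorochromate (C5H5NH[CrO3Cl]), 4 Å MS, CH2Cl2, 25 °C
Reagents that add atoms: none
Why: Babler–Dauben oxidative 1,3-transposition: the tertiary chromate ester should shift to the secondary ring terminus (the more substituted allyl end) and be oxidised to the dienone, which places oxygen on the future C1 and leaves the vinyl carbon (future C6) on the future C5.

Step 3
Reactants: 4 2,4,4-trimethyl-3-vinylcyclohex-2-en-1-one
Product: 5 (R)-2,4,4-trimethyl-3-vinylcyclohex-2-en-1-ol
Conditions: (S)-2-methyl-CBS-oxazaborolidine (10 mol %), catecholborane, PhMe, −78 °C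
Reagents that add atoms: none
Why: Corey–Bakshi–Shibata reduction: the catalyst distinguishes the methyl-substituted alkenyl flank (large) from the CH2 flank (small) and should set the (R)-carbinol (future C1), while catecholborane at low temperature spares the vinyl group.

Step 4
Reactants: 5 (R)-2,4,4-trimethyl-3-vinylcyclohex-2-en-1-ol
Product: 6 (R)-2,4,4-trimethyl-3-vinylcyclohex-2-en-1-yl pivalate
Conditions: PivCl, pyridine, DMAP (cat.), CH2Cl2, 0 → 25 °C
Reagents that add atoms: pivaloyl chloride (CC(C)(C)C(=O)Cl)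
Why: Acylation of the secondary allylic alcohol gives a bulky ester without α-hydrogens that tolerates the bases used later and acts as the stereodirecting group in step 8.

Step 5
Reactants: 6 (R)-2,4,4-trimethyl-3-vinylcyclohex-2-en-1-yl pivalate
Product: 7 (R)-3-formyl-2,4,4-trimethylcyclohex-2-en-1-yl pivalate
Conditions: OsO4 (2 mol %), NaIO4, 2,6-lutidine, dioxane/H2O, 25 °C
Reagents that add atoms: osmium tetroxide (O=[Os](=O)(=O)=O), reoxidised by sodium periodate ([Na+].[O-]I(=O)(=O)=O)
Why: Lemieux–Johnson cleavage: OsO4 should dihydroxylate the unhindered monosubstituted vinyl group in preference to the tetrasubstituted ring alkene, and periodate cleaves the diol to the enal.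

Step 6
Reactants: 8 dimethyl mesaconate
Product: 9 dimethyl 2-(bromomethyl)fumarate (ester groups trans)
Conditions: NBS, AIBN (cat.), PhCF3, 80 °C
Reagents that add atoms: N-bromosuccinimide (O=C1CCC(=O)N1Br)
Why: Wohl–Ziegler bromination of the allylic methyl group through the resonance-stabilised allyl radical should give the primary allylic bromide.

Step 7
Reactants: 9 dimethyl 2-(bromomethyl)fumarate
Product: 10 dimethyl 2-[(diethoxyphosphoryl)methyl]fumarate
Conditions: P(OEt)3, neat, 110 °C
Reagents that add atoms: triethyl phosphite (CCOP(OCC)OCC)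
Why: Michaelis–Arbuzov reaction at the primary allylic bromide should place phosphorus on the future C7.

Step 8
Reactants: 7 (R)-3-formyl-2,4,4-trimethylcyclohex-2-en-1-yl pivalate; 10 dimethyl 2-[(diethoxyphosphoryl)methyl]fumarate
Product: 13 dimethyl (1R,9S,10R)-1-(pivaloyloxy)drima-5,7-diene-11,12-dioate, via E-triene 11 (not isolated), via Z-triene 12 (not isolated)
Conditions: LiHMDS, THF, −78 → 25 °C; then PhMe, 9-fluorenone (10 mol %), hν (405 nm), 90 °C, one pot
Reagents that add atoms: none
Why: Horner–Wadsworth–Emmons olefination of the C6 aldehyde by the C7 phosphonate carbanion forms C6=C7 (E-triene 11); triplet-sensitised E→Z isomerisation then feeds Z-triene 12, which is drained irreversibly by a thermal 6π electrocyclisation that forms C9–C10. The closest known reaction types are domino olefination/6π-electrocyclisation sequences, the sensitised tachysterol-to-previtamin D isomerisation and the thermal closure of previtamin D (the same C10=C5–C6=C7–C8=C9 triene with a ring-embedded, methyl-bearing terminus) to the pyrocalciferols. Ring B closes by a thermally allowed, suprafacial, disrotatory six-electron electrocyclisation, not by an ionic exo or endo cyclisation. The quaternary C10 is set by torquoselectivity under control of C1: the pivalate sits pseudoaxial to avoid allylic 1,2-strain with the C10 methyl and shields its face, so C9 should bond anti to O1, leaving the methyl β and cis to the 1β-oxygen. C9 follows from disrotation (hydrogen inside gives 9β-H), but either C9 epimer is usable because step 9 planarises this centre. The step needs the Z-isomer to close faster than side reactions: the C8 ester (acceptor at position 2 of the triene) should lower the closure barrier below the temperature of 1,5-hydrogen shifts, and the 1,7-hydrogen shift from C15 is a reversible side equilibrium.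

Step 9
Reactants: 13 dimethyl (1R,9S,10R)-1-(pivaloyloxy)drima-5,7-diene-11,12-dioate
Product: 14 dimethyl (1R,9S,10R)-9-hydroxy-1-(pivaloyloxy)drima-5,7-diene-11,12-dioate (9α-OH)
Conditions: KHMDS, THF, −78 °C; then 2-(phenylsulfonyl)-3-phenyloxaziridine, −78 °C; aq. NH4Cl
Reagents that add atoms: 2-(phenylsulfonyl)-3-phenyloxaziridine (O=S(=O)(c1ccccc1)N1OC1c1ccccc1)
Why: Davis enolate hydroxylation: deprotonation at C9 (α to the C11 ester and allylic) gives an extended enolate that should be oxidised at its α-carbon from the α-face, anti to the axial C10 methyl, which sets 9α-OH/9β-CO2Me as in hydroxylations of drimane C9 enolates.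

Step 10
Reactants: 14 dimethyl (1R,9S,10R)-9-hydroxy-1-(pivaloyloxy)drima-5,7-diene-11,12-dioate
Product: 15 drima-5,7-diene-1β,9α,11,12-tetraol
Conditions: DIBAL-H (excess), CH2Cl2, −78 → 0 °C; Rochelle salt
Reagents that add atoms: none
Why: DIBAL-H should reduce both methyl esters to primary alcohols (1,2-reduction of the dienoate) and cleave the pivalate in the same operation, without touching the diene.

Step 11
Reactants: 15 drima-5,7-diene-1β,9α,11,12-tetraol
Product: 16 11,12-bis(tert-butyldimethylsilyloxy)drima-5,7-diene-1β,9α-diol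
Conditions: TBSCl, imidazole, DMF, 0 °C
Reagents that add atoms: tert-butyldimethylsilyl chloride (CC(C)(C)[Si](C)(C)Cl)
Why: Silylation should discriminate on steric grounds, the two primary hydroxyls reacting while the secondary C1–OH next to the quaternary C10 and the tertiary C9–OH do not.

Step 12
Reactants: 16 11,12-bis(tert-butyldimethylsilyloxy)drima-5,7-diene-1β,9α-diol
Product: 17 11,12-bis(tert-butyldimethylsilyloxy)-5α-drim-7-ene-1β,6α,9α-triol
Conditions: BH3·THF (excess), THF, 0 → 25 °C; then NaOH, H2O2, 0 °C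
Reagents that add atoms: hydrogen peroxide (OO)
Why: Hydroboration–oxidation: borane should add syn to the alkyl-substituted C5=C6 bond (C7=C8 is deactivated by its two allylic oxygens) from the α-face, with boron on C6 and hydrogen on C5, so oxidation with retention gives 5α-H/6α-OH and keeps C7=C8, as in the hydroboration of steroidal 5,7-dienes.

Step 13
Reactants: 17 11,12-bis(tert-butyldimethylsilyloxy)-5α-drim-7-ene-1β,6α,9α-triol
Product: 18 1β,6α-diacetoxy-11,12-bis(tert-butyldimethylsilyloxy)-5α-drim-7-en-9α-ol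
Conditions: Ac2O, pyridine, DMAP, 40 °C
Reagents that add atoms: acetic anhydride (CC(=O)OC(C)=O)
Why: DMAP-catalysed acetylation should esterify the two secondary hydroxyls and leave the hindered tertiary C9 hydroxyl free.

Step 14
Reactants: 18 1β,6α-diacetoxy-11,12-bis(tert-butyldimethylsilyloxy)-5α-drim-7-en-9α-ol
Product: 19 1β,6α-diacetoxy-5α-drim-7-ene-9α,11,12-triol
Conditions: HF·pyridine, THF/pyridine, 0 → 25 °C
Reagents that add atoms: none
Why: Acidic fluoride should cleave the primary silyl ethers without the acetate migration from O1 to the neighbouring O11 that basic fluoride could cause.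

Step 15
Reactants: 19 1β,6α-diacetoxy-5α-drim-7-ene-9α,11,12-triol
Product: 20 (1R,5S,6S,9S,10R)-1,6-diacetoxy-9-hydroxydrim-7-ene-11,12-dial
Conditions: (COCl)2, DMSO, CH2Cl2, −78 °C; then Et3N, −78 → 0 °C
Reagents that add atoms: none
Why: Swern oxidation activates both primary alcohols before base is added and should convert them to aldehydes together (no lactol), leaving the tertiary alcohol and acetates untouched; C9 is quaternary and cannot epimerise, as in oxidations of drim-7-ene-9,11,12-triols.

**Compound list**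

1 | 2,6,6-trimethylcyclohex-2-en-1-one | CC1=CCCC(C)(C)C1=O | starting material
2 | vinylmagnesium bromide | C=C[Mg]Br | starting material
3 | 2,6,6-trimethyl-1-vinylcyclohex-2-en-1-ol (racemic) | C=CC1(O)C(C)=CCCC1(C)C | intermediate
4 | 2,4,4-trimethyl-3-vinylcyclohex-2-en-1-one | C=CC1=C(C)C(=O)CCC1(C)C | intermediate
5 | (R)-2,4,4-trimethyl-3-vinylcyclohex-2-en-1-ol | C=CC1=C(C)[C@H](O)CCC1(C)C | intermediate
6 | (R)-2,4,4-trimethyl-3-vinylcyclohex-2-en-1-yl pivalate | C=CC1=C(C)[C@H](OC(=O)C(C)(C)C)CCC1(C)C | intermediate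
7 | (R)-3-formyl-2,4,4-trimethylcyclohex-2-en-1-yl pivalate | O=CC1=C(C)[C@H](OC(=O)C(C)(C)C)CCC1(C)C | intermediate
8 | dimethyl mesaconate | COC(=O)/C(C)=C/C(=O)OC | starting material
9 | dimethyl 2-(bromomethyl)fumarate (ester groups trans) | COC(=O)/C(CBr)=C/C(=O)OC | intermediate
10 | dimethyl 2-[(diethoxyphosphoryl)methyl]fumarate | COC(=O)/C(CP(=O)(OCC)OCC)=C/C(=O)OC | intermediate
11 | E-triene: dimethyl 2-{(E)-2-[(3R)-2,6,6-trimethyl-3-(pivaloyloxy)cyclohex-1-en-1-yl]ethenyl}fumarate (C6=C7 E, ester groups trans) | COC(=O)/C(=C/C(=O)OC)/C=C/C1=C(C)[C@H](OC(=O)C(C)(C)C)CCC1(C)C | intermediate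
12 | Z-triene: dimethyl 2-{(Z)-2-[(3R)-2,6,6-trimethyl-3-(pivaloyloxy)cyclohex-1-en-1-yl]ethenyl}maleate (C6=C7 Z, ester groups cis, H on C9 inside) | COC(=O)/C(=C\C(=O)OC)/C=C\C1=C(C)[C@H](OC(=O)C(C)(C)C)CCC1(C)C | intermediate
13 | dimethyl (1R,9S,10R)-1-(pivaloyloxy)drima-5,7-diene-11,12-dioate (1β-OPiv, 9β-H, 10β-CH3) | C1=C(C(=O)OC)[C@@H](C(=O)OC)[C@@]2(C)[C@H](OC(=O)C(C)(C)C)CCC(C)(C)C2=C1 | intermediate
14 | dimethyl (1R,9S,10R)-9-hydroxy-1-(pivaloyloxy)drima-5,7-diene-11,12-dioate (9α-OH) | C1=C(C(=O)OC)[C@](O)(C(=O)OC)[C@@]2(C)[C@H](OC(=O)C(C)(C)C)CCC(C)(C)C2=C1 | intermediate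
15 | drima-5,7-diene-1β,9α,11,12-tetraol | C1=C(CO)[C@](O)(CO)[C@@]2(C)[C@H](O)CCC(C)(C)C2=C1 | intermediate
16 | 11,12-bis(tert-butyldimethylsilyloxy)drima-5,7-diene-1β,9α-diol | C1=C(CO[Si](C)(C)C(C)(C)C)[C@](O)(CO[Si](C)(C)C(C)(C)C)[C@@]2(C)[C@H](O)CCC(C)(C)C2=C1 | intermediate
17 | 11,12-bis(tert-butyldimethylsilyloxy)-5α-drim-7-ene-1β,6α,9α-triol | O[C@H]1C=C(CO[Si](C)(C)C(C)(C)C)[C@](O)(CO[Si](C)(C)C(C)(C)C)[C@@]2(C)[C@H](O)CCC(C)(C)[C@H]12 | intermediate
18 | 1β,6α-diacetoxy-11,12-bis(tert-butyldimethylsilyloxy)-5α-drim-7-en-9α-ol | CC(=O)O[C@H]1C=C(CO[Si](C)(C)C(C)(C)C)[C@](O)(CO[Si](C)(C)C(C)(C)C)[C@@]2(C)[C@H](OC(C)=O)CCC(C)(C)[C@H]12 | intermediate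
19 | 1β,6α-diacetoxy-5α-drim-7-ene-9α,11,12-triol | CC(=O)O[C@H]1C=C(CO)[C@](O)(CO)[C@@]2(C)[C@H](OC(C)=O)CCC(C)(C)[C@H]12 | intermediate
20 | (1R,5S,6S,9S,10R)-1,6-diacetoxy-9-hydroxydrim-7-ene-11,12-dial | CC(=O)O[C@H]1C=C(C=O)[C@](O)(C=O)[C@@]2(C)[C@H](OC(C)=O)CCC(C)(C)[C@H]12 | target

**Count and risks**

Total step count: 15. Longest linear sequence: 13 steps (steps 1–5, 8, 9–15).

Step 8. The photoisomerisation may not feed the ring closure cleanly: the E-triene may persist, the polyene ester may degrade under irradiation, or the 1,7-hydrogen shift may compete. Facial control by the C1 pivalate may also be eroded at the temperature needed. The fallback builds the Z-triene with defined geometry from an alkyne. It sets out from 7, which is homologated with dimethyl (1-diazo-2-oxopropyl)phosphonate and K2CO3 in MeOH (Ohira–Bestmann) to (R)-3-ethynyl-2,4,4-trimethylcyclohex-2-en-1-yl pivalate F1. Sonogashira coupling of this enyne with dimethyl bromomaleate (ester groups cis; Pd(PPh3)2Cl2, CuI, iPr2NH) should give dimethyl 2-{[(3R)-2,6,6-trimethyl-3-(pivaloyloxy)cyclohex-1-en-1-yl]ethynyl}maleate F2. Semi-hydrogenation over Pd on CaCO3 poisoned with Pb(OAc)2 and quinoline should deliver Z-triene 12, which is warmed in toluene to close to 13, where the route is rejoined.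

Step 12. Hydroboration of the conjugated diene may show poor regio- or facial selectivity, a 1,3-shift of the allylic borane, or attack on C7=C8. The fallback replaces it by a reduce–oxidise–invert sequence and runs from 16 to 18. Hydrogenation of the 5,6-bond from the α-face (H2, Raney Ni, EtOAc), as for steroidal 5,7-dienes, should give 11,12-bis(tert-butyldimethylsilyloxy)-5α-drim-7-ene-1β,9α-diol F3. Acetylation (Ac2O, DMAP, pyridine) gives 1β-acetoxy-11,12-bis(tert-butyldimethylsilyloxy)-5α-drim-7-en-9α-ol F4. Allylic oxidation at C6 (CrO3·3,5-dimethylpyrazole, CH2Cl2, −20 °C) gives 1β-acetoxy-9α-hydroxy-11,12-bis(tert-butyldimethylsilyloxy)-5α-drim-7-en-6-one F5. Luche reduction (NaBH4, CeCl3·7H2O, MeOH) should deliver hydride from the open α-face to 1β-acetoxy-11,12-bis(tert-butyldimethylsilyloxy)-5α-drim-7-ene-6β,9α-diol F6. Mitsunobu inversion with acetic acid (PPh3, DIAD) then gives the 6α-acetate 18.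

Step 9. The extended enolate may be oxidised at C7 or C5 instead of C9, deprotonation at the neopentyl C9 may be incomplete, or facial selectivity may be low. The fallback runs from 13 to 14 and separates enolisation from oxidation. Compound 13 is converted with KHMDS and TMSCl (THF, −78 °C) into its trimethylsilyl ketene acetal, methyl (1R,10S)-9-[methoxy(trimethylsilyloxy)methylidene]-1-(pivaloyloxy)-11-nordrima-5,7-dien-12-oate F7. Rubottom oxidation (mCPBA, NaHCO3, CH2Cl2, −20 °C; aqueous acid work-up) should epoxidise the most electron-rich C9=C11 bond from the α-face and give 14.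

**Further compounds**

F1 | step 8 | (R)-3-ethynyl-2,4,4-trimethylcyclohex-2-en-1-yl pivalate | C#CC1=C(C)[C@H](OC(=O)C(C)(C)C)CCC1(C)C
F2 | step 8 | dimethyl 2-{[(3R)-2,6,6-trimethyl-3-(pivaloyloxy)cyclohex-1-en-1-yl]ethynyl}maleate (ester groups cis) | COC(=O)/C(C#CC1=C(C)[C@H](OC(=O)C(C)(C)C)CCC1(C)C)=C\C(=O)OC
F3 | step 12 | 11,12-bis(tert-butyldimethylsilyloxy)-5α-drim-7-ene-1β,9α-diol | C1C=C(CO[Si](C)(C)C(C)(C)C)[C@](O)(CO[Si](C)(C)C(C)(C)C)[C@@]2(C)[C@H](O)CCC(C)(C)[C@H]12
F4 | step 12 | 1β-acetoxy-11,12-bis(tert-butyldimethylsilyloxy)-5α-drim-7-en-9α-ol | C1C=C(CO[Si](C)(C)C(C)(C)C)[C@](O)(CO[Si](C)(C)C(C)(C)C)[C@@]2(C)[C@H](OC(C)=O)CCC(C)(C)[C@H]12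
F5 | step 12 | 1β-acetoxy-9α-hydroxy-11,12-bis(tert-butyldimethylsilyloxy)-5α-drim-7-en-6-one | O=C1C=C(CO[Si](C)(C)C(C)(C)C)[C@](O)(CO[Si](C)(C)C(C)(C)C)[C@@]2(C)[C@H](OC(C)=O)CCC(C)(C)[C@H]12
F6 | step 12 | 1β-acetoxy-11,12-bis(tert-butyldimethylsilyloxy)-5α-drim-7-ene-6β,9α-diol | O[C@@H]1C=C(CO[Si](C)(C)C(C)(C)C)[C@](O)(CO[Si](C)(C)C(C)(C)C)[C@@]2(C)[C@H](OC(C)=O)CCC(C)(C)[C@H]12
F7 | step 9 | methyl (1R,10S)-9-[methoxy(trimethylsilyloxy)methylidene]-1-(pivaloyloxy)-11-nordrima-5,7-dien-12-oate (trimethylsilyl ketene acetal of 13) | C1=C(C(=O)OC)C(=C(OC)O[Si](C)(C)C)[C@@]2(C)[C@H](OC(=O)C(C)(C)C)CCC(C)(C)C2=C1
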